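**Plan**

1. Retrosynthetic cuts: first the ester C–O bond at C-1′ (formed with inversion), then C-1′–O (from C-1′–Si), then in one operation the ring bonds C3–C4 and O1–C5. This leads back to (S)-2-(triethylsilyloxy)heptanal and (S)-3-(dimethylphenylsilyl)dodeca-1,11-diene.
2. Enabling feature: ring O1 and the C-3 hydroxyl sit on neighbouring carbons (C2, C3), and C5 bears the oxygenated carbon C-1′. So C2–C3 is an α-oxy aldehyde and, with silicon in place of the C-1′ oxygen, C4=C5 is an allylsilane whose β-silyl cation at C5 is closed by O1.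
3. Forward order: aldehyde in 3 steps, silane in 4 steps; the tetrahydrofuran (the only ring) arises in the annulation; then PMB ether, C–Si to C–OH, Mitsunobu lauroylation, PMB removal.
4. Stereochemistry: C2 from methyl (S)-glycidate; C3 from chelate-controlled addition; C5 relayed from the silane stereocentre (Cu-catalysed asymmetric allylic silylation) by anti SE2′ attack; C-1′ carried as C–Si, oxidised with retention, then inverted in the esterification.

Key step: step 8

Assumption: in step 7 the sense of induction depends on the chiral carbene ligand, so the ligand enantiomer used is the one that delivers the (S)-silane.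

**Step 1**
Reactants: 1 methyl (S)-glycidate; 2 n-butylmagnesium bromide
Product: 3 methyl (S)-2-hydroxyheptanoate
Conditions: n-BuMgBr (1.3 equiv), CuI (10 mol %), THF, −78 → −40 °C; aq. NH4Cl
Reagents that add atoms: none
Why: Copper-catalysed Grignard opening of the epoxide at its unsubstituted carbon should outrun addition to the ester at low temperature; the stereocentre is not touched, so (S) is carried over.

**Step 2**
Reactants: 3 methyl (S)-2-hydroxyheptanoate
Product: 4 methyl (S)-2-(triethylsilyloxy)heptanoate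
Conditions: Et3SiCl, imidazole, DMF, 0 °C → rt
Reagents that add atoms: chlorotriethylsilane CC[Si](Cl)(CC)CC
Why: Standard silylation of a secondary alcohol; the small Et3Si group is chosen because it can still take part in a chelate and is easily lost from oxygen in step 8.

**Step 3**
Reactants: 4 methyl (S)-2-(triethylsilyloxy)heptanoate
Product: 5 (S)-2-(triethylsilyloxy)heptanal
Conditions: i-Bu2AlH (1.1 equiv), CH2Cl2, −78 °C; MeOH, then aq. potassium sodium tartrate; used at once
Reagents that add atoms: none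
Why: Partial ester reduction: the aluminium hemiacetal, held by the α-silyloxy oxygen, is stable at −78 °C and releases the aldehyde only on work-up, under non-basic conditions that should not epimerise C-2.

**Step 4**
Reactants: 6 dec-9-enal; 7 triethyl phosphonoacetate
Product: 8 ethyl (E)-dodeca-2,11-dienoate
Conditions: NaH, THF, 0 °C → rt
Reagents that add atoms: none
Why: Horner–Wadsworth–Emmons olefination with a stabilised phosphonate anion should give the (E)-enoate by thermodynamic control of the oxaphosphetane.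

**Step 5**
Reactants: 8 ethyl (E)-dodeca-2,11-dienoate
Product: 9 (E)-dodeca-2,11-dien-1-ol
Conditions: i-Bu2AlH (2.3 equiv), CH2Cl2, −78 → 0 °C; aq. potassium sodium tartrate
Reagents that add atoms: none
Why: 1,2-Reduction of an enoate to the allylic alcohol, with both alkenes untouched.

**Step 6**
Reactants: 9 (E)-dodeca-2,11-dien-1-ol
Product: 10 diethyl (E)-dodeca-2,11-dien-1-yl phosphate
Conditions: (EtO)2P(O)Cl, pyridine, DMAP (cat.), CH2Cl2, 0 °C
Reagents that add atoms: diethyl chlorophosphate CCOP(=O)(Cl)OCC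
Why: O-Phosphorylation of a primary allylic alcohol gives the leaving group needed for copper-catalysed γ-selective substitution.

**Step 7**
Reactants: 10 diethyl (E)-dodeca-2,11-dien-1-yl phosphate
Product: 11 (S)-dodeca-1,11-dien-3-yl(dimethyl)phenylsilane
Conditions: PhMe2Si–B(pin) (1.5 equiv), CuCl (5 mol %), chiral C2-symmetric imidazolinium salt (N-heterocyclic carbene precursor, 6 mol %), NaOMe (1.5 equiv), CH2Cl2, 0 °C
Reagents that add atoms: (dimethylphenylsilyl)boronic acid pinacol ester CC1(C)OB(OC1(C)C)[Si](C)(C)c1ccccc1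
Why: Copper-catalysed asymmetric allylic silylation: the silylcopper species formed by Si–B/Cu–OMe exchange attacks the γ-carbon (SN2′) to give the branched silane, and the chiral carbene ligand selects the alkene face and so sets the (S) silicon-bearing centre; the isolated chain-end alkene is not a substrate.

**Step 8**
Reactants: 5 (S)-2-(triethylsilyloxy)heptanal; 11 (S)-dodeca-1,11-dien-3-yl(dimethyl)phenylsilane
Product: 14 (2S,3S,5R)-5-[(1S)-1-(dimethylphenylsilyl)dec-9-en-1-yl]-2-pentyltetrahydrofuran-3-ol, via β-silyl cation 12 (not isolated), via silyloxonium ion 13 (not isolated)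
Conditions: SnCl4 (1.1 equiv), CH2Cl2, −78 °C, 5 precomplexed 10 min, then 11 (1.3 equiv), −78 → −40 °C; then H2O, NaHCO3 wash
Reagents that add atoms: none
Why: SnCl4 binds the aldehyde oxygen and the α-silyloxy oxygen of 5 in a five-membered chelate, and the terminal CH2 of allylsilane 11 adds to the carbonyl carbon on the chelate face anti to the pentyl group (C3–C4 bond; C-3 S, 2,3-cis), giving the silicon-bridged β-silyl cation 12 at C-5. The ether oxygen O1, released from tin and placed 1,5 to the cation, opens it at C-5 anti to silicon (5-exo-tet closure of the tetrahydrofuran ring; O1–C5 bond) to give silyloxonium ion 13, which loses Et3Si to chloride. The closest known reaction type is the Lewis-acid-promoted formal [3+2] annulation of α-silyloxy aldehydes with allylsilanes to 3-hydroxytetrahydrofurans, combined here with the anti-SE2′ chirality transfer of α-substituted allylsilanes. C-5 (R) is controlled by the silane stereocentre: reaction through the conformer whose carbinyl H eclipses the double bond, with both new bonds formed on the alkene face opposite silicon, fixes silicon anti to O1 across C-1′/C-5 and, with (S)-11, the 3,5-trans ring. C-1′ is not touched and keeps silicon as a latent hydroxyl. The step needs chelate over Felkin addition (small Et3Si ether, bidentate SnCl4), closure by O1 over loss of silicon or 1,2-silyl migration (hindered PhMe2Si; O1 closes a five-membered ring directly), and reaction at the allylsilane and not the chain-end alkene (only the former gains β-silicon stabilisation).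

**Step 9**
Reactants: 14 (2S,3S,5R)-5-[(1S)-1-(dimethylphenylsilyl)dec-9-en-1-yl]-2-pentyltetrahydrofuran-3-ol
Product: 15 (2S,3S,5R)-5-[(1S)-1-(dimethylphenylsilyl)dec-9-en-1-yl]-3-(4-methoxybenzyloxy)-2-pentyltetrahydrofuran
Conditions: NaH, 4-methoxybenzyl chloride, Bu4NI (cat.), DMF, 0 °C → rt
Reagents that add atoms: 4-methoxybenzyl chloride COc1ccc(CCl)cc1
Why: Williamson etherification of the only free hydroxyl; the PMB ether tolerates base, fluoride and peroxide and is removed oxidatively at the end without touching the ester or the alkene.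

**Step 10**
Reactants: 15 (2S,3S,5R)-5-[(1S)-1-(dimethylphenylsilyl)dec-9-en-1-yl]-3-(4-methoxybenzyloxy)-2-pentyltetrahydrofuran
Product: 16 (1S)-1-[(2R,4S,5S)-4-(4-methoxybenzyloxy)-5-pentyltetrahydrofuran-2-yl]dec-9-en-1-ol
Conditions: t-BuOOH, KH, N-methylpyrrolidone, rt; then Bu4NF, 70 °C
Reagents that add atoms: tert-butyl hydroperoxide CC(C)(C)OO
Why: Tamao–Fleming oxidation under nucleophilic conditions: peroxide anion adds to silicon and the aryl, then the alkyl group migrate from silicon to oxygen with retention at C-1′ (S); no electrophile is present, so the terminal alkene and the PMB ether should survive.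

**Step 11**
Reactants: 16 (1S)-1-[(2R,4S,5S)-4-(4-methoxybenzyloxy)-5-pentyltetrahydrofuran-2-yl]dec-9-en-1-ol; 17 dodecanoic acid
Product: 18 (1R)-1-[(2R,4S,5S)-4-(4-methoxybenzyloxy)-5-pentyltetrahydrofuran-2-yl]dec-9-en-1-yl dodecanoate
Conditions: PPh3, diisopropyl azodicarboxylate, toluene, 0 °C → rt
Reagents that add atoms: none
Why: Mitsunobu esterification: the alkoxyphosphonium ion is displaced by laurate in an SN2 step with inversion, which turns the (1S) carbinol from the annulation into the required (1R) ester and installs the acyl chain in the same operation.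

**Step 12**
Reactants: 18 (1R)-1-[(2R,4S,5S)-4-(4-methoxybenzyloxy)-5-pentyltetrahydrofuran-2-yl]dec-9-en-1-yl dodecanoate
Product: 19 (1R)-1-[(2R,4S,5S)-4-hydroxy-5-pentyltetrahydrofuran-2-yl]dec-9-en-1-yl dodecanoate (CNP0219213.1)
Conditions: DDQ (1.3 equiv), CH2Cl2/pH 7 buffer (10:1), 0 °C → rt
Reagents that add atoms: none
Why: Oxidative PMB cleavage by hydride abstraction from the electron-rich benzylic position and hydrolysis of the oxocarbenium ion; the ester, the isolated alkene and all stereocentres are unaffected.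

**Compound list**

1 | methyl (S)-glycidate | COC(=O)[C@@H]1CO1 | starting material
2 | n-butylmagnesium bromide | CCCC[Mg]Br | starting material
3 | methyl (S)-2-hydroxyheptanoate | CCCCC[C@H](O)C(=O)OC | intermediate
4 | methyl (S)-2-(triethylsilyloxy)heptanoate | CCCCC[C@H](O[Si](CC)(CC)CC)C(=O)OC | intermediate
5 | (S)-2-(triethylsilyloxy)heptanal | CCCCC[C@H](O[Si](CC)(CC)CC)C=O | intermediate
6 | dec-9-enal | C=CCCCCCCCC=O | starting material
7 | triethyl phosphonoacetate | CCOC(=O)CP(=O)(OCC)OCC | starting material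
8 | ethyl (E)-dodeca-2,11-dienoate | C=CCCCCCCC/C=C/C(=O)OCC | intermediate
9 | (E)-dodeca-2,11-dien-1-ol | C=CCCCCCCC/C=C/CO | intermediate
10 | diethyl (E)-dodeca-2,11-dien-1-yl phosphate | C=CCCCCCCC/C=C/COP(=O)(OCC)OCC | intermediate
11 | (S)-dodeca-1,11-dien-3-yl(dimethyl)phenylsilane | C=C[C@H](CCCCCCCC=C)[Si](C)(C)c1ccccc1 | intermediate
12 | β-silyl cation (open-chain zwitterionic tin alkoxide, cation at C-5; not isolated) | CCCCC[C@H](O[Si](CC)(CC)CC)[C@@H](O[Sn-](Cl)(Cl)(Cl)Cl)C[CH+][C@H](CCCCCCCC=C)[Si](C)(C)c1ccccc1 | intermediate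
13 | silyloxonium ion (ring closed, Et3Si still on O1; not isolated) | C=CCCCCCCC[C@H]([Si](C)(C)c1ccccc1)[C@H]2C[C@H](O[Sn-](Cl)(Cl)(Cl)Cl)[C@H](CCCCC)[O+]2[Si](CC)(CC)CC | intermediate
14 | (2S,3S,5R)-5-[(1S)-1-(dimethylphenylsilyl)dec-9-en-1-yl]-2-pentyltetrahydrofuran-3-ol | C=CCCCCCCC[C@H]([Si](C)(C)c1ccccc1)[C@H]1C[C@H](O)[C@H](CCCCC)O1 | intermediate
15 | (2S,3S,5R)-5-[(1S)-1-(dimethylphenylsilyl)dec-9-en-1-yl]-3-(4-methoxybenzyloxy)-2-pentyltetrahydrofuran | C=CCCCCCCC[C@H]([Si](C)(C)c1ccccc1)[C@H]1C[C@H](OCc2ccc(OC)cc2)[C@H](CCCCC)O1 | intermediate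
16 | (1S)-1-[(2R,4S,5S)-4-(4-methoxybenzyloxy)-5-pentyltetrahydrofuran-2-yl]dec-9-en-1-ol | C=CCCCCCCC[C@H](O)[C@H]1C[C@H](OCc2ccc(OC)cc2)[C@H](CCCCC)O1 | intermediate
17 | dodecanoic acid (lauric acid) | CCCCCCCCCCCC(=O)O | starting material
18 | (1R)-1-[(2R,4S,5S)-4-(4-methoxybenzyloxy)-5-pentyltetrahydrofuran-2-yl]dec-9-en-1-yl dodecanoate | C=CCCCCCCC[C@@H](OC(=O)CCCCCCCCCCC)[C@H]1C[C@H](OCc2ccc(OC)cc2)[C@H](CCCCC)O1 | intermediate
19 | (1R)-1-[(2R,4S,5S)-4-hydroxy-5-pentyltetrahydrofuran-2-yl]dec-9-en-1-yl dodecanoate | C=CCCCCCCC[C@@H](OC(=O)CCCCCCCCCCC)[C@H]1C[C@H](O)[C@H](CCCCC)O1 | target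

**Summary**

Total step count: 12 (branches of 3 and 4 steps, then 5 steps after their union).
Longest linear sequence: 9 steps (steps 4–12, from dec-9-enal).

**Steps most likely to fail**

1. Step 8. What may go wrong: Felkin instead of chelate addition at C-3; erosion of alkene-face control at C-5, because the silane-dictated face opposes the 3,5-cis closure that the carbonyl-addition geometry is expected to prefer; or loss of silicon to an open-chain homoallylic alcohol. The fallback sets out from 5 and 11 and comes back at 14. The union is run in its non-chelated sense, in which all control elements should reinforce one another: 5 and 11 with BF3·OEt2 in CH2Cl2 at −78 °C should give, by Felkin addition, the C-3 epimer (2S,3R,5R)-5-[(1S)-1-(dimethylphenylsilyl)dec-9-en-1-yl]-2-pentyltetrahydrofuran-3-ol F1, whose C-3 oxygen and C-5 side chain are cis. Oxidation with Dess–Martin periodinane/NaHCO3 in CH2Cl2 should give the ketone (2S,5R)-5-[(1S)-1-(dimethylphenylsilyl)dec-9-en-1-yl]-2-pentyldihydrofuran-3(2H)-one F2. Reduction with LiBH(s-Bu)3 in THF at −78 °C, with hydride delivered anti to the adjacent pentyl group, should then give 14.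

2. Step 10. What may go wrong: fluoride- or base-induced β-elimination of the ring oxygen from the β-alkoxysilane (ring opening), or incomplete cleavage of the Si–phenyl bond. The fallback sets out from 14 and comes back at 19; it replaces nucleophilic by electrophilic activation of silicon and uses an acid-stable, oxidatively removable ether. NaH and 2-(bromomethyl)naphthalene in DMF should give (2S,3S,5R)-5-[(1S)-1-(dimethylphenylsilyl)dec-9-en-1-yl]-3-(naphthalen-2-ylmethoxy)-2-pentyltetrahydrofuran F3. Ipso-protodesilylation with HBF4·OEt2 in CH2Cl2 at 0 °C should give the fluorosilane (2S,3S,5R)-5-[(1S)-1-(fluorodimethylsilyl)dec-9-en-1-yl]-3-(naphthalen-2-ylmethoxy)-2-pentyltetrahydrofuran F4. Oxidation with H2O2, KF and KHCO3 in THF/MeOH should give, with retention, (1S)-1-[(2R,4S,5S)-4-(naphthalen-2-ylmethoxy)-5-pentyltetrahydrofuran-2-yl]dec-9-en-1-ol F5. Mitsunobu reaction with 17 (PPh3, diisopropyl azodicarboxylate) should give (1R)-1-[(2R,4S,5S)-4-(naphthalen-2-ylmethoxy)-5-pentyltetrahydrofuran-2-yl]dec-9-en-1-yl dodecanoate F6, and DDQ in wet CH2Cl2 should release 19.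

3. Step 11. What may go wrong: slow SN2 displacement at a hindered carbinol next to the ring oxygen with a weakly acidic aliphatic acid, elimination, or participation of the ring oxygen leading to retention or ring expansion. The fallback sets out from 16 and comes back at 18; it replaces the SN2 inversion by oxidation and stereoselective reduction. Dess–Martin periodinane should give the ketone 1-[(2R,4S,5S)-4-(4-methoxybenzyloxy)-5-pentyltetrahydrofuran-2-yl]dec-9-en-1-one F7. Felkin-controlled reduction with LiBH(s-Bu)3 in THF at −78 °C should give the threo alcohol (1R)-1-[(2R,4S,5S)-4-(4-methoxybenzyloxy)-5-pentyltetrahydrofuran-2-yl]dec-9-en-1-ol F8. Acylation with dodecanoyl chloride, pyridine and DMAP in CH2Cl2 should give 18.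

**Further compounds**

F1 | step 8 | (2S,3R,5R)-5-[(1S)-1-(dimethylphenylsilyl)dec-9-en-1-yl]-2-pentyltetrahydrofuran-3-ol | C=CCCCCCCC[C@H]([Si](C)(C)c1ccccc1)[C@H]1C[C@@H](O)[C@H](CCCCC)O1
F2 | step 8 | (2S,5R)-5-[(1S)-1-(dimethylphenylsilyl)dec-9-en-1-yl]-2-pentyldihydrofuran-3(2H)-one | C=CCCCCCCC[C@H]([Si](C)(C)c1ccccc1)[C@H]1CC(=O)[C@H](CCCCC)O1
F3 | step 10 | (2S,3S,5R)-5-[(1S)-1-(dimethylphenylsilyl)dec-9-en-1-yl]-3-(naphthalen-2-ylmethoxy)-2-pentyltetrahydrofuran | C=CCCCCCCC[C@H]([Si](C)(C)c1ccccc1)[C@H]1C[C@H](OCc2ccc3ccccc3c2)[C@H](CCCCC)O1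
F4 | step 10 | (2S,3S,5R)-5-[(1S)-1-(fluorodimethylsilyl)dec-9-en-1-yl]-3-(naphthalen-2-ylmethoxy)-2-pentyltetrahydrofuran | C=CCCCCCCC[C@H]([Si](C)(C)F)[C@H]1C[C@H](OCc2ccc3ccccc3c2)[C@H](CCCCC)O1
F5 | step 10 | (1S)-1-[(2R,4S,5S)-4-(naphthalen-2-ylmethoxy)-5-pentyltetrahydrofuran-2-yl]dec-9-en-1-ol | C=CCCCCCCC[C@H](O)[C@H]1C[C@H](OCc2ccc3ccccc3c2)[C@H](CCCCC)O1
F6 | step 10 | (1R)-1-[(2R,4S,5S)-4-(naphthalen-2-ylmethoxy)-5-pentyltetrahydrofuran-2-yl]dec-9-en-1-yl dodecanoate | C=CCCCCCCC[C@@H](OC(=O)CCCCCCCCCCC)[C@H]1C[C@H](OCc2ccc3ccccc3c2)[C@H](CCCCC)O1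
F7 | step 11 | 1-[(2R,4S,5S)-4-(4-methoxybenzyloxy)-5-pentyltetrahydrofuran-2-yl]dec-9-en-1-one | C=CCCCCCCCC(=O)[C@H]1C[C@H](OCc2ccc(OC)cc2)[C@H](CCCCC)O1
F8 | step 11 | (1R)-1-[(2R,4S,5S)-4-(4-methoxybenzyloxy)-5-pentyltetrahydrofuran-2-yl]dec-9-en-1-ol | C=CCCCCCCC[C@@H](O)[C@H]1C[C@H](OCc2ccc(OC)cc2)[C@H](CCCCC)O1
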